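**Retrosynthetic overview**

- Ring B (the γ-lactone) is closed late, in step 13. In one pot, C11–C12 is made from an alkenyl boronate and CO2, and C6–O1 from an alkyl boronate and perborate. The ring then closes at the acyl carbon, which lies outside the ring fusion, so the trans fusion is reachable on the finished cyclohexane.
- Enabling feature: C-6 (sp3) and C-11 (sp2) both carry a pinacolboryl group, 1,3 to each other across C-7 and trans-diequatorial on the cyclohexane (ring A).
- The bis(boronate) comes from a 2-iodocyclohexenone by Suzuki coupling with 1,1-diborylethene (C7–C11) and copper-boryl conjugate addition (C6–B, sets C-6 and C-7). Hydride then sets C-8.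
- C-10 is set by vinyl cuprate addition trans to the C-5 side chain. C-5 is set by a catalytic asymmetric Diels–Alder reaction that forms ring A (step 2). C-15 is carried as a vinylsilane and turned into the acid at the end.

Key step: step 13

Remark on numbering: elemane numbering is used (ring A = C-5 to C-10; C-1/C-2 the vinyl on C-10; C-3/C-4/C-15 the unit on C-5; C-11/C-12/C-13 the unit on C-7); β is the face of the C-10 methyl group.

The oxazaborolidinium catalyst of step 2 is used as the enantiomer that delivers (1R)-4.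

**Route**

Step 1
Reactants: 1 (E)-pent-3-en-2-one
Product: 2 (E)-triisopropyl(penta-1,3-dien-2-yloxy)silane
Conditions: LDA, THF, −78 °C; then TIPSOTf, −78 to 0 °C
Reagents that add atoms: triisopropylsilyl trifluoromethanesulfonate, CC(C)[Si](OS(=O)(=O)C(F)(F)F)(C(C)C)C(C)C
Why: kinetic deprotonation of the enone at the α′-methyl group and O-silylation (silyl enol ether formation) give the cross-conjugated 2-silyloxydiene with the (E)-alkene untouched; no stereocentre is formed.

Step 2
Reactants: 2 (E)-triisopropyl(penta-1,3-dien-2-yloxy)silane; 3 acrolein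
Product: 4 (1R,2S)-2-methyl-4-(triisopropylsilyloxy)cyclohex-3-ene-1-carbaldehyde
Conditions: B-(o-tolyl)oxazaborolidine from α,α-diphenylprolinol (C24H24BNO, 15 mol%; the enantiomer that leads to (1R,2S)-4), HNTf2 (12 mol%), CH2Cl2, −78 °C
Reagents that add atoms: none
Why: a cationic oxazaborolidine-catalysed Diels–Alder reaction closes ring A with the aldehyde para to the silyloxy group and ortho to the methyl group; the catalyst face sets C-5, and the endo (cis) methyl centre at C-10 is removed again in step 5.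

Step 3
Reactants: 4 (1R,2S)-2-methyl-4-(triisopropylsilyloxy)cyclohex-3-ene-1-carbaldehyde
Product: 5 (3R,4R)-4-ethynyl-3-methyl-1-(triisopropylsilyloxy)cyclohex-1-ene
Conditions: Me3SiCHN2, n-BuLi, THF, −78 °C; then 4, −78 to 0 °C
Reagents that add atoms: (trimethylsilyl)diazomethane, C[Si](C)(C)C=[N+]=[N-]
Why: the Colvin rearrangement (Seyferth–Gilbert-type homologation) converts the aldehyde into the terminal alkyne at low temperature, so the α-centre C-5 should not epimerise.

Step 4
Reactants: 5 (3R,4R)-4-ethynyl-3-methyl-1-(triisopropylsilyloxy)cyclohex-1-ene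
Product: 6 triethyl{1-[(1R,2S)-2-methyl-4-(triisopropylsilyloxy)cyclohex-3-en-1-yl]vinyl}silane
Conditions: Et3SiH, [Cp*Ru(MeCN)3]PF6 (2 mol%), CH2Cl2, 0 °C to rt
Reagents that add atoms: triethylsilane, CC[SiH](CC)CC
Why: ruthenium-catalysed Markovnikov hydrosilylation of the terminal alkyne (Trost) gives the 1,1-disubstituted vinylsilane, which masks the C-4/C-3 acrylic unit against every later nucleophile and base.

Step 5
Reactants: 6 triethyl{1-[(1R,2S)-2-methyl-4-(triisopropylsilyloxy)cyclohex-3-en-1-yl]vinyl}silane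
Product: 7 (R)-3-methyl-4-[1-(triethylsilyl)vinyl]cyclohex-2-en-1-one
Conditions: Pd(OAc)2 (10 mol%), O2 (1 atm), DMSO, 60 °C
Reagents that add atoms: none
Why: Saegusa–Ito oxidation of the silyl enol ether (palladium enolate, β-hydride loss from C-10) gives the β-methyl enone regiospecifically and leaves C-5 as the only stereocentre.

Step 6
Reactants: 7 (R)-3-methyl-4-[1-(triethylsilyl)vinyl]cyclohex-2-en-1-one
Product: 9 (3S,4R)-3-methyl-4-[1-(triethylsilyl)vinyl]-3-vinylcyclohexan-1-one, via silyl enol ether 8 (not isolated)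
Conditions: CH2=CHMgBr, CuBr·SMe2 (10 mol%), Me3SiCl, THF, −78 to −40 °C; then 1 M HCl, 0 °C
Reagents that add atoms: vinylmagnesium bromide, C=C[Mg]Br
Why: copper-catalysed conjugate addition delivers the vinyl group anti to the C-5 side chain (held pseudoaxial by allylic strain with the C-10 methyl), which sets the quaternary C-10 with vinyl trans to the side chain.

Step 7
Reactants: 9 (3S,4R)-3-methyl-4-[1-(triethylsilyl)vinyl]-3-vinylcyclohexan-1-one
Product: 10 (4R,5S)-5-methyl-4-[1-(triethylsilyl)vinyl]-5-vinylcyclohex-2-en-1-one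
Conditions: IBX (2.5 equiv), DMSO, 70 °C
Reagents that add atoms: none
Why: IBX dehydrogenation of the ketone can only go towards C-7/C-6 because the other α-carbon has no β-hydrogen (C-10 is quaternary), so the enone forms with one regiochemistry and cannot aromatise.

Step 8
Reactants: 10 (4R,5S)-5-methyl-4-[1-(triethylsilyl)vinyl]-5-vinylcyclohex-2-en-1-one
Product: 11 (4R,5S)-2-iodo-5-methyl-4-[1-(triethylsilyl)vinyl]-5-vinylcyclohex-2-en-1-one
Conditions: I2, pyridine, CH2Cl2, rt
Reagents that add atoms: iodine, [I][I]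
Why: Johnson α-iodination of the enone (pyridine conjugate addition, iodination of the enolate, elimination) puts the coupling handle on C-7.

Step 9
Reactants: 11 (4R,5S)-2-iodo-5-methyl-4-[1-(triethylsilyl)vinyl]-5-vinylcyclohex-2-en-1-one
Product: 12 (4R,5S)-5-methyl-2-[1-(pinacolboryl)vinyl]-4-[1-(triethylsilyl)vinyl]-5-vinylcyclohex-2-en-1-one
Conditions: CH2=C(Bpin)2 (2 equiv), Pd(PtBu3)2 (5 mol%), K3PO4 (aq), THF, rt
Reagents that add atoms: 2,2'-(ethene-1,1-diyl)bis(4,4,5,5-tetramethyl-1,3,2-dioxaborolane), C=C(B1OC(C)(C)C(C)(C)O1)B1OC(C)(C)C(C)(C)O1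
Why: Suzuki–Miyaura mono-coupling of the 1,1-diborylalkene with the alkenyl iodide forms C7–C11 and leaves the second boron on C-11 as the later carboxylation site.

Step 10
Reactants: 12 (4R,5S)-5-methyl-2-[1-(pinacolboryl)vinyl]-4-[1-(triethylsilyl)vinyl]-5-vinylcyclohex-2-en-1-one
Product: 13 (2R,3S,4R,5S)-5-methyl-3-(pinacolboryl)-2-[1-(pinacolboryl)vinyl]-4-[1-(triethylsilyl)vinyl]-5-vinylcyclohexan-1-one
Conditions: B2pin2 (1.1 equiv), CuCl (5 mol%), Xantphos (5 mol%), NaOtBu (10 mol%), MeOH (2 equiv), THF, 0 °C to rt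
Reagents that add atoms: bis(pinacolato)diboron, CC1(C)OB(OC1(C)C)B1OC(C)(C)C(C)(C)O1
Why: copper-catalysed conjugate borylation should add boron to C-6 from the α face, anti to the C-5 side chain and the axial C-10 methyl, and C-7 (α to the ketone) should equilibrate in the basic medium to the equatorial 7β-alkenyl epimer trans to the new C–B bond.

Step 11
Reactants: 13 (2R,3S,4R,5S)-5-methyl-3-(pinacolboryl)-2-[1-(pinacolboryl)vinyl]-4-[1-(triethylsilyl)vinyl]-5-vinylcyclohexan-1-one
Product: 14 (1R,2R,3S,4R,5S)-5-methyl-3-(pinacolboryl)-2-[1-(pinacolboryl)vinyl]-4-[1-(triethylsilyl)vinyl]-5-vinylcyclohexan-1-ol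
Conditions: LiBH(s-Bu)3 (L-Selectride), THF, −78 °C; aq NH4Cl (no peroxide work-up)
Reagents that add atoms: none
Why: the bulky hydride attacks the C-8 ketone equatorially from the α face (the β face is blocked by the axial C-10 methyl), which gives the axial 8β-alcohol cis to the C-7 substituent.

Step 12
Reactants: 14 (1R,2R,3S,4R,5S)-5-methyl-3-(pinacolboryl)-2-[1-(pinacolboryl)vinyl]-4-[1-(triethylsilyl)vinyl]-5-vinylcyclohexan-1-ol
Product: 15 the 8β-tiglate of 14
Conditions: tiglic anhydride, DMAP, Et3N, CH2Cl2, rt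
Reagents that add atoms: tiglic anhydride, C/C=C(\C)C(=O)OC(=O)/C(C)=C/C
Why: DMAP-catalysed acylation of the only free hydroxyl installs the (E)-2-methylbut-2-enoate without touching a stereocentre.

Step 13
Reactants: 15 the 8β-tiglate of 14
Product: 18 8β-tigloyloxy-4-(triethylsilyl)-15-norelema-1,3,11(13)-trien-12,6α-olide, via cesium carboxylate 16 (not isolated), via hydroxy acid 17 (not isolated)
Conditions: CO2 (1 atm), chloro[1,3-bis(2,6-diisopropylphenyl)imidazol-2-ylidene]copper, (IPr)CuCl (5 mol%), CsF (3 equiv), DMF, 80 °C; then NaBO3·4H2O, THF/H2O, rt; then 1 M HCl, rt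
Reagents that add atoms: carbon dioxide, O=C=O; sodium perborate, [Na+].[O-]OB=O
Why: Monovalent copper fluoride formed from (IPr)CuCl and CsF transmetalates only the sp2 C-11–B bond and the alkenylcopper inserts CO2 to give acrylate 16 (C11–C12); added perborate then turns the untouched sp3 C-6–B bond into C-6–O1 by migration of carbon from boron to oxygen, and acidification lets this hydroxyl close onto C-12. The closest known reaction types are the copper-catalysed carboxylation of alkenylboronic esters with CO2, the perborate oxidation of secondary alkyl pinacolboronates and the acid lactonisation of a γ-hydroxy acid. The ring closed is the γ-lactone (ring B), by 5-exo-trig acyl substitution at C-12, an atom outside the ring fusion; this makes the trans (diequatorial) fusion accessible, whereas displacement at C-6 by the tethered carboxylate could only reach the cis-fused isomer. No new stereocentre is created: the 6α configuration comes from the stereoretentive carbon-to-oxygen migration and C-7 is untouched. The selectivity needed is carboxylation of the alkenyl and not the alkyl boronate (secondary alkyl pinacolboronates do not transmetalate to copper under these conditions), oxidation after and not before CO2 uptake (secured by the order of addition), and lactonisation by the C-6 hydroxyl alone (C-8 is esterified and C-15 is still masked as the vinylsilane).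

Step 14
Reactants: 18 8β-tigloyloxy-4-(triethylsilyl)-15-norelema-1,3,11(13)-trien-12,6α-olide
Product: 19 4-iodo-8β-tigloyloxy-15-norelema-1,3,11(13)-trien-12,6α-olide
Conditions: NIS, 2,6-lutidine, (CF3)2CHOH, 0 °C
Reagents that add atoms: N-iodosuccinimide, O=C1CCC(=O)N1I
Why: ipso-iododesilylation of the vinylsilane (electrophilic substitution steered by the β-silyl cation) exchanges silicon for iodine, while the electron-poor α-methylene lactone and tiglate and the unactivated vinyl group should not react.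

Step 15
Reactants: 19 4-iodo-8β-tigloyloxy-15-norelema-1,3,11(13)-trien-12,6α-olide
Product: 20 8β-tigloyloxyelema-1,3,11(13)-trien-12,6α-olid-15-oic acid (target)
Conditions: CO (1 atm), Pd(OAc)2 (5 mol%), PPh3 (10 mol%), KOAc, DMF, rt; then H2O, pH 3
Reagents that add atoms: carbon monoxide, [C-]#[O+]; water, O
Why: palladium-catalysed hydroxycarbonylation of the alkenyl iodide (oxidative addition to zerovalent palladium, CO insertion, acetate capture, hydrolysis of the mixed anhydride) gives the 2-substituted acrylic acid under conditions that leave lactone, tiglate and all stereocentres alone.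

**Compound list**

1 | (E)-pent-3-en-2-one | C/C=C/C(C)=O | starting material
2 | (E)-triisopropyl(penta-1,3-dien-2-yloxy)silane | C=C(O[Si](C(C)C)(C(C)C)C(C)C)/C=C/C | intermediate
3 | acrolein (prop-2-enal) | C=CC=O | starting material
4 | (1R,2S)-2-methyl-4-(triisopropylsilyloxy)cyclohex-3-ene-1-carbaldehyde (cis) | C[C@H]1C=C(O[Si](C(C)C)(C(C)C)C(C)C)CC[C@H]1C=O | intermediate
5 | (3R,4R)-4-ethynyl-3-methyl-1-(triisopropylsilyloxy)cyclohex-1-ene (cis) | C[C@H]1C=C(O[Si](C(C)C)(C(C)C)C(C)C)CC[C@H]1C#C | intermediate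
6 | triethyl{1-[(1R,2S)-2-methyl-4-(triisopropylsilyloxy)cyclohex-3-en-1-yl]vinyl}silane | C[C@H]1C=C(O[Si](C(C)C)(C(C)C)C(C)C)CC[C@H]1C(=C)[Si](CC)(CC)CC | intermediate
7 | (R)-3-methyl-4-[1-(triethylsilyl)vinyl]cyclohex-2-en-1-one | CC1=CC(=O)CC[C@H]1C(=C)[Si](CC)(CC)CC | intermediate
8 | trimethylsilyl enol ether of 9 (C-8 O-silylated, C8=C9 double bond; C-10 methyl β, vinyl α, C-5 side chain β) | C=C[C@]1(C)C=C(O[Si](C)(C)C)CC[C@H]1C(=C)[Si](CC)(CC)CC | intermediate
9 | (3S,4R)-3-methyl-4-[1-(triethylsilyl)vinyl]-3-vinylcyclohexan-1-one (vinyl trans to the side chain) | C=C[C@]1(C)CC(=O)CC[C@H]1C(=C)[Si](CC)(CC)CC | intermediate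
10 | (4R,5S)-5-methyl-4-[1-(triethylsilyl)vinyl]-5-vinylcyclohex-2-en-1-one | C=C[C@]1(C)CC(=O)C=C[C@H]1C(=C)[Si](CC)(CC)CC | intermediate
11 | (4R,5S)-2-iodo-5-methyl-4-[1-(triethylsilyl)vinyl]-5-vinylcyclohex-2-en-1-one | C=C[C@]1(C)CC(=O)C(I)=C[C@H]1C(=C)[Si](CC)(CC)CC | intermediate
12 | (4R,5S)-5-methyl-2-[1-(4,4,5,5-tetramethyl-1,3,2-dioxaborolan-2-yl)vinyl]-4-[1-(triethylsilyl)vinyl]-5-vinylcyclohex-2-en-1-one | C=C[C@]1(C)CC(=O)C(C(=C)B2OC(C)(C)C(C)(C)O2)=C[C@H]1C(=C)[Si](CC)(CC)CC | intermediate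
13 | (2R,3S,4R,5S)-5-methyl-3-(pinacolboryl)-2-[1-(pinacolboryl)vinyl]-4-[1-(triethylsilyl)vinyl]-5-vinylcyclohexan-1-one (6α-boryl, 7β-alkenyl, 5β-side chain, 10β-methyl) | C=C[C@]1(C)CC(=O)[C@@H](C(=C)B2OC(C)(C)C(C)(C)O2)[C@H](B3OC(C)(C)C(C)(C)O3)[C@H]1C(=C)[Si](CC)(CC)CC | intermediate
14 | (1R,2R,3S,4R,5S)-5-methyl-3-(pinacolboryl)-2-[1-(pinacolboryl)vinyl]-4-[1-(triethylsilyl)vinyl]-5-vinylcyclohexan-1-ol (8β-hydroxyl) | C=C[C@]1(C)C[C@@H](O)[C@@H](C(=C)B2OC(C)(C)C(C)(C)O2)[C@H](B3OC(C)(C)C(C)(C)O3)[C@H]1C(=C)[Si](CC)(CC)CC | intermediate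
15 | (1R,2R,3S,4R,5S)-5-methyl-3-(pinacolboryl)-2-[1-(pinacolboryl)vinyl]-4-[1-(triethylsilyl)vinyl]-5-vinylcyclohexyl (E)-2-methylbut-2-enoate | C=C[C@]1(C)C[C@@H](OC(=O)/C(C)=C/C)[C@@H](C(=C)B2OC(C)(C)C(C)(C)O2)[C@H](B3OC(C)(C)C(C)(C)O3)[C@H]1C(=C)[Si](CC)(CC)CC | intermediate
16 | cesium 2-[7β-yl]acrylate of 15 (C-11 boron replaced by CO2Cs; C-6 boronate retained) | C=C[C@]1(C)C[C@@H](OC(=O)/C(C)=C/C)[C@@H](C(=C)C(=O)[O-])[C@H](B2OC(C)(C)C(C)(C)O2)[C@H]1C(=C)[Si](CC)(CC)CC.[Cs+] | intermediate
17 | 6α-hydroxy acid (C-12 carboxylic acid, 6α-OH, 8β-tiglate, C-4 triethylsilyl) | C=C[C@]1(C)C[C@@H](OC(=O)/C(C)=C/C)[C@@H](C(=C)C(=O)O)[C@H](O)[C@H]1C(=C)[Si](CC)(CC)CC | intermediate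
18 | 8β-tigloyloxy-4-(triethylsilyl)-15-norelema-1,3,11(13)-trien-12,6α-olide (trans-fused lactone) | C=C[C@]1(C)C[C@@H](OC(=O)/C(C)=C/C)[C@H]2C(=C)C(=O)O[C@@H]2[C@H]1C(=C)[Si](CC)(CC)CC | intermediate
19 | 4-iodo-8β-tigloyloxy-15-norelema-1,3,11(13)-trien-12,6α-olide | C=C[C@]1(C)C[C@@H](OC(=O)/C(C)=C/C)[C@H]2C(=C)C(=O)O[C@@H]2[C@H]1C(=C)I | intermediate
20 | 8β-tigloyloxyelema-1,3,11(13)-trien-12,6α-olid-15-oic acid (5αH, 6βH, 7αH, 8αH, 10β-methyl) | C=C[C@]1(C)C[C@@H](OC(=O)/C(C)=C/C)[C@H]2C(=C)C(=O)O[C@@H]2[C@H]1C(=C)C(=O)O | target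

**Totals and risks**

Total step count: 15. Longest linear sequence: 15 steps (from 1).

Step 13 is the most likely to fail. The hindered 1,1-disubstituted alkenyl boron may fail to transmetalate, or may be protodeboronated, so that CO2 is not taken up. The fallback sets out from 15: NaI and chloramine-T in THF/water exchange the sp2 boron for iodine to give the 11-iodo analogue of 15 F1. Palladium-catalysed hydroxycarbonylation (CO, Pd(OAc)2, PPh3, KOAc, DMF; then water) gives the free acrylic acid with the C-6 boronate retained F2. NaBO3·4H2O and then 1 M HCl convert it by way of 17 into 18, where the route is rejoined.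

Step 10 is the second risk. The boryl copper may attack from the wrong face, or the C11=C13 double bond may migrate into conjugation under base while C-7 equilibrates. The fallback sets out from 12: tert-butyl hydroperoxide and DBU epoxidise the enone anti to the C-5 side chain to give the 6α,7α-epoxy ketone F3. Sodium phenylselenide (from (PhSe)2 and NaBH4, AcOH, EtOH) cleaves the C-7–O bond to the 6α-hydroxy ketone F4. LiBH(s-Bu)3 gives the 6α,8β-diol F5, and one equivalent of tiglic anhydride with DMAP acylates the less hindered C-8 hydroxyl to give the 8-tiglate F6. Copper-catalysed carboxylation (CO2, (IPr)CuCl, CsF, DMF) and 1 M HCl then lead by way of 17 to 18.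

Step 2 is the third risk. Enantiofacial discrimination may be low with the unsubstituted enal, or the diene may add to the aldehyde carbonyl instead. The fallback sets out from 2: the (S)-B-(o-tolyl)oxazaborolidinium catalyst with 2,2,2-trifluoroethyl acrylate gives the 2,2,2-trifluoroethyl (1R,2S)-2-methyl-4-(triisopropylsilyloxy)cyclohex-3-ene-1-carboxylate F7. DIBAL-H in CH2Cl2 at −78 °C reduces it to aldehyde 4.

Further compounds
F1 | step 13 | 11-iodo analogue of 15 (alkenyl boron replaced by iodine, C-6 boronate retained) | C=C[C@]1(C)C[C@@H](OC(=O)/C(C)=C/C)[C@@H](C(=C)I)[C@H](B2OC(C)(C)C(C)(C)O2)[C@H]1C(=C)[Si](CC)(CC)CC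
F2 | step 13 | free acrylic acid with the C-6 boronate retained | C=C[C@]1(C)C[C@@H](OC(=O)/C(C)=C/C)[C@@H](C(=C)C(=O)O)[C@H](B2OC(C)(C)C(C)(C)O2)[C@H]1C(=C)[Si](CC)(CC)CC
F3 | step 10 | 6α,7α-epoxy ketone from 12 | C=C[C@]1(C)CC(=O)[C@]2(C(=C)B3OC(C)(C)C(C)(C)O3)O[C@@H]2[C@H]1C(=C)[Si](CC)(CC)CC
F4 | step 10 | 6α-hydroxy ketone (7β-alkenyl boronate) | C=C[C@]1(C)CC(=O)[C@@H](C(=C)B2OC(C)(C)C(C)(C)O2)[C@H](O)[C@H]1C(=C)[Si](CC)(CC)CC
F5 | step 10 | 6α,8β-diol | C=C[C@]1(C)C[C@@H](O)[C@@H](C(=C)B2OC(C)(C)C(C)(C)O2)[C@H](O)[C@H]1C(=C)[Si](CC)(CC)CC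
F6 | step 10 | 8-tiglate of the 6α,8β-diol | C=C[C@]1(C)C[C@@H](OC(=O)/C(C)=C/C)[C@@H](C(=C)B2OC(C)(C)C(C)(C)O2)[C@H](O)[C@H]1C(=C)[Si](CC)(CC)CC
F7 | step 2 | 2,2,2-trifluoroethyl (1R,2S)-2-methyl-4-(triisopropylsilyloxy)cyclohex-3-ene-1-carboxylate | C[C@H]1C=C(O[Si](C(C)C)(C(C)C)C(C)C)CC[C@H]1C(=O)OCC(F)(F)F
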